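The data are simulated from invented constants, and the scatter is random.

In the vessel, starting material goes two ways, to homo dimer and to target, and I looked for how the rate of its loss follows its concentration.

| flask | starting material | coupling partner | temperature | remark | time |
|---|---|---|---|---|---|
| south-east | 0.050 M | 0.025 M | −15 °C | run made earlier |  |
| north | 0.025 M | 0.025 M | 0 °C | run made earlier |  |
| north-west | 0.10 M | 0.025 M | −15 °C | run made earlier |  |
| alder | 0.050 M (fed, over 1.5 min) | 0.0250 M | 0 °C | all else is in the flask from the start; the feed brings no volume worth counting | 2.0 min |
| birch | 0.050 M | 0.0250 M (in portions, 4, over 1.5 min) | 0 °C | first portion at the start, last at 1.5 min | 2.0 min |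
| ash | 0.050 M | 0.0250 M (fed, over 1.5 min) |  | the addition at −30 °C, then warmed to 0 °C; the feed brings no volume worth counting | 2.0 min |
| maple | 0.050 M | 0.0250 M |  | everything together at the start at −30 °C, warmed to 0 °C at 1.5 min | 2.0 min |
| elm | 0.050 M | 0.0250 M | 0 °C | everything together at the start | 2.0 min |

| run | time / min | homo dimer / % | target / % |
|---|---|---|---|
| south-east | 0.333 | 34 | 10 |
| south-east | 0.500 | 41 | 5 |
| south-east | 0.833 | 50 | 8 |
| south-east | 1.33 | 59 | 10 |
| south-east | 2.00 | 68 | 10 |
| south-east | 3.00 | 78 | 7 |
| north | 0.417 | 40 | 13 |
| north | 0.833 | 52 | 20 |
| north | 1.33 | 60 | 16 |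
| north | 1.50 | 64 | 21 |
| north | 2.00 | 70 | 19 |
| north | 2.50 | 66 | 17 |
| north-west | 0.417 | 51 | 6 |
| north-west | 0.667 | 60 | 4 |
| north-west | 1.00 | 71 | 9 |
| north-west | 2.00 | 79 | 11 |
| north-west | 3.00 | 82 | 9 |
| north-west | 5.00 | 86 | 5 |

(standard deviation of a reading: 2 percentage points)

- the flask with the highest amount of homo dimer, in percent of the starting material charged ("all alike" if they lie within 1.5 percentage points) (alder / birch / ash / maple / elm / all alike)
- final homo dimer, as a percentage of the starting material charged, in alder
- final homo dimer, as a percentage of the starting material charged, in birch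
- final homo dimer, as a percentage of the starting material charged, in ash
- final homo dimer, as a percentage of the starting material charged, in maple
- final homo dimer, as a percentage of the starting material charged, in elm

- percentages count the starting material that a species holds: one homo dimer counts as two
- the numbers in the tables scatter with a standard deviation of 2 percentage points

Two starting material make each homo dimer, so I tried a rate in the square of its concentration. The time to halve it is then inverse to the concentration standing at that moment. The south-east run tested this. At 0.333 min it had 56.0 % left, and 77.3 % of the loss was homo dimer, which gave a halving time of 0.548 min. That time predicted 21.5 % left at 2.00 min, and I read 22.0 %. A first-order fall gave 3.07 %.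

The same reckoning on the first north reading gave 0.490 min at 0.025 M and 0 °C. At 0.050 M it runs twice as fast, which gives 0.245 min. I carried this forward as the dimer clock: the time the homo dimer route takes by itself to halve the starting material at 0.050 M and 0 °C, lengthening as the concentration falls.

The ladder began there. Next came 0.548 min at −15 °C, and I extrapolated 1.23 min at −30 °C by taking the same factor again. Above these stood the addition, 1.5 min, and the end, 2.0 min. So in elm I reckoned 10.9 % left at the end. Maple stayed cold for 1.5 min, and I used the extrapolated clock for that stretch. I reckoned 45.0 % left at warming and 23.5 % at the end, and I took ash as the same. For target I took the north reading, 19 % of half this charge, so 9.50 %. My homo dimer was 79.6 % in elm and 67.0 % in maple and ash. I left alder and birch unreckoned.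

The forecast named birch, with 74 % in alder, 88 % in birch, 74 % in ash, 72 % in maple and 85 % in elm, and said: “Birch: partner is scarce early, so slightly less target”. Its elm stood higher than mine, and so did its maple.

The flasks gave 75.1 % in alder, 80.4 % in birch, 66.8 % in ash, 66.8 % in maple and 76.5 % in elm, so birch stood highest.

    starting material + coupling partner → target (k = 1.50 M⁻¹ s⁻¹, Ea = 53.0 kJ mol⁻¹)
    2 coupling partner → side product (k = 7.80 M⁻¹ s⁻¹, Ea = 42.0 kJ mol⁻¹)
    2 starting material → homo dimer (k = 0.720 M⁻¹ s⁻¹, Ea = 41.0 kJ mol⁻¹)
    (constants at 0 °C)

Maple held 55.7 % of its starting material at warming, more than the 45.0 % I had reckoned. In ash at 2.00 min, 23.1 % of the starting material remained, and its half-life by the target step was 6.5 min. The dimer clock at that concentration reads 1.06 min, which is shorter.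

Ash left until 3.0 min runs 1.00 min longer. The clock leaves 11.9 % of the starting material and brings homo dimer to 78.0 %. The computed flask holds 77.8 %, with 11 % left.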